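(The earlier runs and the new flask are calculated for an exercise; the scatter is artificial.)

Ask how much target the west run holds at 68 min. Its charge is that of the east run, whose last reading stands at 34 min, so the task is to extend one curve by 34.0 min.

| flask | substrate | partner | target | time |
|---|---|---|---|---|
| east | 0.300 M | 0.240 M |  |  |
| south | 0.120 M | 0.0600 M |  |  |
| south-east | 0.300 M | 0.360 M |  |  |
| north-east | 0.300 M | 0.240 M | 0.0900 M |  |
| west | 0.300 M | 0.240 M |  | 68 min |

| east run: time / min | east run: [target] / M | south run: time / min | south run: [target] / M | south-east run: time / min | south-east run: [target] / M | north-east run: time / min | north-east run: [target] / M |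
|---|---|---|---|---|---|---|---|
| 1.4 | 0.0035 | 1.4 | 0 | 1.4 | 0.0023 | 1.4 | 0.1298 |
| 2.2 | 0 | 2.2 | 5 × 10⁻⁴ | 2.2 | 0.0083 | 2.2 | 0.1492 |
| 3.4 | 0.0148 | 3.4 | 0.0022 | 3.4 | 0.0160 | 3.4 | 0.1755 |
| 5.4 | 0.0283 | 5.4 | 0.0020 | 5.4 | 0.0498 | 5.4 | 0.2158 |
| 8.6 | 0.0661 | 8.6 | 0.0013 | 8.6 | 0.1104 | 8.6 | 0.2457 |
| 14 | 0.1150 | 14 | 0.0082 | 14 | 0.1827 | 14 | 0.2722 |
| 21 | 0.1440 | 21 | 0.0153 | 21 | 0.2168 | 21 | 0.2816 |
| 34 | 0.1633 | 34 | 0.0204 | 34 | 0.2372 | 34 | 0.2901 |

(standard deviation of a reading: 0.002 M)

- reaction order in [substrate] at the outset, round the charge of the east run, defined at two percent of the substrate turned into target (one fixed amount of target, the same in the runs compared)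
- reaction order in [partner] at the outset, round the charge of the east run, defined at two percent of the substrate turned into target
- target in the west run at 68 min, as a share of the substrate charged

- Overall: substrate + partner -> target.
- Constant volume, constant temperature.
- An order is taken over about fifteen percent of the charge, up and down.

Climb the time scales of the east run from the quick one upward. On the first rung, take the east readings at 5.4 min and 8.6 min and read from them a mean growth time of 3.77 min, the time in which target grows by a factor e over that stretch. The north-east run, seeded with target, has made 0.0855 M by 3.4 min, more than the 0.0148 M of the east run, and this seeded comparison is what marks autocatalysis here.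

On the second rung, replace each late stretch of the east curve by its mean rate: 0.00414 M min⁻¹ from 14 min to 21 min, then 0.00148 M min⁻¹ up to 34 min. Set at midpoints 10.0 min apart, they give the tail time τ, the time in which the rate of making target falls by a factor e, of 9.74 min, longer than the growth time. The charge holds less partner than substrate, which makes the partner the limiting reagent.

On the third rung, note that the stretch asked about spans 3.49 τ, so nearly all of what the tail still holds arrives in time. A rate decaying this way still owes its present value times τ, here 0.00742 M. Check the mean against the exact sum of the decay, 0.00690 M: the gap is less than the scatter of a reading. My reckoning for the west run is therefore 56.7%; it offers no order.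

The forecast gives 0.9 in substrate, 0.9 in partner and 62% for the west run, within 57% to 72%, holding that “the catalyst seems to die”. Its share stands above mine.

The flask gives 0.76 in substrate, 0.64 in partner and 55.2% for the west run.

    substrate ⇌ intermediate (0.03396 min⁻¹, 0.07260 min⁻¹)
    intermediate + partner → target (1.020 L mol⁻¹ min⁻¹)
    substrate + partner + target → 2 target (4.032 L² mol⁻² min⁻¹)
    partner → lost reagent (0.02808 min⁻¹)

In the east run the steps intermediate + partner → target and substrate + partner + target → 2 target together carried target to half of the substrate charged at 23.0 min, while partner → lost reagent ran beside them with a partner life of 35.6 min, longer than τ. The west run ends 0.00233 M above the last east reading, where τ allowed 0.00690 M. The south-east run, whose mean rate up to 21 min and τ put 0.241 M at 34 min, read 0.2372 M.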